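## Retrosynthetic overview

- **Numbering (calamenene):** C1 carries CH3, C4 isopropyl, C6 the aryl CH3 and C8 the OH. Unit A is bonded through C7 and unit B (primed) through C5'. The target is (1S,4R,1'S,4'R), and all four centres come from C5 and C2 of (+)-menthol.
- **Feature used:** the C8 hydroxyl and the C6' methyl lie on either side of the C7–C5' bond, so they are read as the two halves of a C8–O–CH2–C6' bridge (a pyran ring), and C8'–OH is read as C8'–Si. Aromatic ring B then consists of three two-carbon pieces: C4a'/C5', C6'/C7' and C8'/C8a'.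
- **Key disconnection:** the bridged biaryl comes from a triyne. C4a'≡C5' and C8a'≡C8' sit on the C4'–C3'–C2'–C1' chain and C6'≡C7' sits on the O–CH2 group. One [2+2+2] closes ring B, its saturated ring and the pyran.
- **Triyne:** it is assembled from propargyl bromide, the C7 iodide of unit A and a monosilylated diyne (Sonogashira coupling). The diyne comes from menthone by ozonolysis of the kinetic silyl enol ether, which leaves the two chain ends at different oxidation levels.
- **Ring order:** the menthol ring becomes the saturated ring of unit A. Aromatic ring A is annulated onto it (Shapiro formylation, Stobbe benzannulation). Three rings then form in one step, and the pyran is opened again at the end.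

Key step: step 20

Assumption: the SMILES defines the four sp3 centres but not the sense of the hindered C7–C5' axis, so the route is held to the sp3 centres. The axis should follow the twist of the bridged precursor, and atropisomers, if both form, would be separated at the end.

## Route

Step 1
Reactants: 1 (+)-menthol
Product: 2 (+)-menthone
Conditions: aq. NaOCl, AcOH, 0 °C to rt
Reagents that add atoms: none
Why: Hypochlorite oxidation of a secondary alcohol is fast at low temperature, so the ketone should form before the isopropyl-bearing α-carbon can epimerise, and the two centres kept here are the source of all four stereocentres of the target.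

Step 2
Reactants: 2 (+)-menthone
Product: 3 (+)-menthone (E)-2,4,6-triisopropylbenzenesulfonylhydrazone
Conditions: 2,4,6-triisopropylbenzenesulfonyl hydrazide, cat. HCl, MeOH, rt; recrystallisation
Reagents that add atoms: 2,4,6-triisopropylbenzenesulfonyl hydrazide, NNS(=O)(=O)c1c(C(C)C)cc(C(C)C)cc1C(C)C
Why: In this acid-catalysed hydrazone condensation the sulfonamide nitrogen should settle anti to the isopropyl-bearing carbon, and recrystallisation should remove any epimer formed by ene-hydrazine tautomerism.

Step 3
Reactants: 3 (+)-menthone (E)-2,4,6-triisopropylbenzenesulfonylhydrazone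
Product: 5 (3S,6R)-6-isopropyl-3-methylcyclohex-1-ene-1-carbaldehyde, via vinyllithium 4 (not isolated)
Conditions: nBuLi (2.2 equiv), TMEDA–hexane, −78 to 0 °C; DMF, −78 °C to rt; aq. NH4Cl
Reagents that add atoms: N,N-dimethylformamide, CN(C)C=O
Why: In the Shapiro reaction the syn-directed second deprotonation takes a ring CH2 hydrogen, loss of sulfinate and N2 gives the less substituted vinyllithium, and formylation leaves both allylic stereocentres untouched.

Step 4
Reactants: 5 (3S,6R)-6-isopropyl-3-methylcyclohex-1-ene-1-carbaldehyde; 6 dimethyl succinate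
Product: 7 (E)-4-[(3S,6R)-6-isopropyl-3-methylcyclohex-1-en-1-yl]-3-(methoxycarbonyl)but-3-enoic acid
Conditions: 6 (1.5 equiv), KOtBu, tBuOH–THF, 0 °C; 5 added slowly, 0 °C to rt; aq. HCl
Reagents that add atoms: none
Why: The Stobbe condensation (aldol addition, lactonisation, E1cB opening) should give the E half-ester with the CH2CO2H arm cis to the cyclohexenyl group, and slow addition of the aldehyde to the enolate suppresses γ-deprotonation, the only path that could scramble the methyl-bearing centre.

Step 5
Reactants: 7 (E)-4-[(3S,6R)-6-isopropyl-3-methylcyclohex-1-en-1-yl]-3-(methoxycarbonyl)but-3-enoic acid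
Product: 9 methyl (5S,8R)-4-acetoxy-8-isopropyl-5-methyl-5,6,7,8-tetrahydronaphthalene-2-carboxylate, via free phenol ester 8 (not isolated)
Conditions: Ac2O, NaOAc, reflux
Reagents that add atoms: acetic anhydride, CC(=O)OC(C)=O
Why: In this Stobbe-type benzannulation the activated acid closes a six-membered ring onto the ring alkene CH, loss of that hydrogen aromatises the new ring and the phenol is acetylated in situ, while the two sp3 centres become benzylic without being touched.

Step 6
Reactants: 9 methyl (5S,8R)-4-acetoxy-8-isopropyl-5-methyl-5,6,7,8-tetrahydronaphthalene-2-carboxylate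
Product: 10 (5R,8S)-3-(hydroxymethyl)-5-isopropyl-8-methyl-5,6,7,8-tetrahydronaphthalen-1-ol
Conditions: LiAlH4, THF, 0 °C to rt
Reagents that add atoms: none
Why: Hydride reduction of esters takes the benzoate to the benzylic alcohol and cleaves the aryl acetate in the same operation.

Step 7
Reactants: 10 (5R,8S)-3-(hydroxymethyl)-5-isopropyl-8-methyl-5,6,7,8-tetrahydronaphthalen-1-ol
Product: 11 (1S,4R)-8-hydroxycalamenene
Conditions: H2 (3 bar), Pd/C, EtOH, cat. HCl, rt
Reagents that add atoms: none
Why: Acid-assisted catalytic hydrogenolysis of a primary benzylic alcohol gives the C6 methyl group, and the tertiary benzylic C–H centres are inert to Pd/C at room temperature.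

Step 8
Reactants: 11 (1S,4R)-8-hydroxycalamenene
Product: 12 (1S,4R)-8-(methoxymethoxy)calamenene
Conditions: MOMCl, iPr2NEt, CH2Cl2, 0 to 40 °C
Reagents that add atoms: chloromethyl methyl ether, COCCl
Why: O-Alkylation to the MOM acetal protects the phenol, installs the directing group for step 9 and blocks benzofuran formation in step 17.

Step 9
Reactants: 12 (1S,4R)-8-(methoxymethoxy)calamenene
Product: 14 (1S,4R)-7-iodo-8-(methoxymethoxy)calamenene, via C7 aryllithium 13 (not isolated)
Conditions: nBuLi, TMEDA, Et2O, 0 °C to rt; I2, THF, −78 °C to rt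
Reagents that add atoms: iodine, II
Why: In this directed ortho metalation C7 is the only free position ortho to the OMOM group, which fixes a regiochemistry that electrophilic iodination (C5 against C7) could not guarantee, and the tertiary benzylic C1–H is too hindered for lateral lithiation.

Step 10
Reactants: 2 (+)-menthone
Product: 16 {[(3S,6R)-6-isopropyl-3-methylcyclohex-1-en-1-yl]oxy}trimethylsilane, via lithium enolate 15 (not isolated)
Conditions: LiN(iPr)2 (LDA), THF, −78 °C; TMSCl, −78 °C to rt
Reagents that add atoms: chlorotrimethylsilane, C[Si](C)(C)Cl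
Why: Kinetic enolisation takes the unhindered ring CH2 rather than the tertiary C–H next to isopropyl, so O-silylation traps the less substituted enol ether and the isopropyl-bearing centre keeps its configuration.

Step 11
Reactants: 16 {[(3S,6R)-6-isopropyl-3-methylcyclohex-1-en-1-yl]oxy}trimethylsilane
Product: 18 (2R,5S)-2-isopropyl-5-methyl-6-oxohexanoic acid, via trimethylsilyl ester 17 (not isolated)
Conditions: O3, CH2Cl2, −78 °C; Me2S, −78 °C to rt; water work-up, used crude
Reagents that add atoms: ozone, [O-][O+]=O
Why: Ozonolysis of a silyl enol ether cleaves the ring C=C into a silyl ester at the isopropyl end and an aldehyde at the methyl end, which differentiates the two chain ends where ozonolysis of the plain menthene would not.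

Step 12
Reactants: 18 (2R,5S)-2-isopropyl-5-methyl-6-oxohexanoic acid
Product: 19 (2R,5S)-2-isopropyl-5-methylhept-6-ynoic acid
Conditions: dimethyl (1-diazo-2-oxopropyl)phosphonate, K2CO3 (3 equiv), MeOH, 0 °C to rt; aq. HCl
Reagents that add atoms: dimethyl (1-diazo-2-oxopropyl)phosphonate, COP(=O)(OC)C(=[N+]=[N-])C(C)=O
Why: The Ohira–Bestmann variant of the Seyferth–Gilbert homologation converts the aldehyde into the terminal alkyne under carbonate conditions that α-methyl aldehydes normally tolerate without epimerisation, and the carboxylate is inert.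

Step 13
Reactants: 19 (2R,5S)-2-isopropyl-5-methylhept-6-ynoic acid
Product: 20 (2R,5S)-2-isopropyl-5-methylhept-6-yn-1-ol
Conditions: LiAlH4, THF, 0 °C to reflux
Reagents that add atoms: none
Why: Hydride reduction of the carboxylic acid gives the primary alcohol and leaves an isolated terminal alkyne alone.

Step 14
Reactants: 20 (2R,5S)-2-isopropyl-5-methylhept-6-yn-1-ol; 21 benzyl(chloro)dimethylsilane
Product: 24 (2R,5S)-7-[benzyl(dimethyl)silyl]-2-isopropyl-5-methylhept-6-yn-1-ol, via dilithio alkynolate 22 (not isolated), via bis-silylated compound 23 (not isolated)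
Conditions: nBuLi (2.2 equiv), THF, −78 °C; 21 (2.2 equiv), −78 °C to rt; 1 M HCl, THF, rt
Reagents that add atoms: none
Why: Acetylide C-silylation by double deprotonation, double silylation and mild acid hydrolysis is the standard route to C-silylated alkynols, because the Si–O bond is cleaved far faster than the alkynyl C–Si bond.

Step 15
Reactants: 24 (2R,5S)-7-[benzyl(dimethyl)silyl]-2-isopropyl-5-methylhept-6-yn-1-ol
Product: 25 (2R,5S)-7-[benzyl(dimethyl)silyl]-2-isopropyl-5-methylhept-6-ynal
Conditions: Dess–Martin periodinane, CH2Cl2, 0 °C to rt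
Reagents that add atoms: none
Why: Dess–Martin oxidation stops at the aldehyde under nearly neutral conditions, so the α-isopropyl centre and the alkynylsilane should survive.

Step 16
Reactants: 25 (2R,5S)-7-[benzyl(dimethyl)silyl]-2-isopropyl-5-methylhept-6-ynal
Product: 26 benzyl[(3S,6R)-6-isopropyl-3-methylocta-1,7-diyn-1-yl]dimethylsilane
Conditions: TMSCHN2, LiN(iPr)2 (LDA), THF, −78 °C; then 25, −78 °C to rt
Reagents that add atoms: (trimethylsilyl)diazomethane, C[Si](C)(C)C=[N+]=[N-]
Why: The Colvin rearrangement (addition, Peterson-type loss of silanolate, loss of N2, 1,2-hydrogen shift) gives the terminal alkyne at low temperature without the carbonate/methanol medium of step 12, which would strip the alkynylsilane.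

Step 17
Reactants: 14 (1S,4R)-7-iodo-8-(methoxymethoxy)calamenene; 26 benzyl[(3S,6R)-6-isopropyl-3-methylocta-1,7-diyn-1-yl]dimethylsilane
Product: 27 (1S,4R)-7-{(3R,6S)-8-[benzyl(dimethyl)silyl]-3-isopropyl-6-methylocta-1,7-diyn-1-yl}-8-(methoxymethoxy)calamenene
Conditions: PdCl2(PPh3)2 (5 mol %), CuI (10 mol %), Et3N–THF, degassed, 60 °C
Reagents that add atoms: none
Why: In this Sonogashira coupling only the isopropyl-side alkyne has a C–H, aryl iodides couple even between two ortho groups, and the MOM ether prevents the 5-endo closure to a benzofuran that a free ortho phenol would undergo.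

Step 18
Reactants: 27 (1S,4R)-7-{(3R,6S)-8-[benzyl(dimethyl)silyl]-3-isopropyl-6-methylocta-1,7-diyn-1-yl}-8-(methoxymethoxy)calamenene
Product: 28 (1S,4R)-7-{(3R,6S)-8-[benzyl(dimethyl)silyl]-3-isopropyl-6-methylocta-1,7-diyn-1-yl}-8-hydroxycalamenene
Conditions: cat. HCl, MeOH–THF, 40 °C
Reagents that add atoms: none
Why: Acid-catalysed acetal exchange removes the MOM group, and neither the alkynylsilane nor the benzylsilane is labile to dilute acid.

Step 19
Reactants: 28 (1S,4R)-7-{(3R,6S)-8-[benzyl(dimethyl)silyl]-3-isopropyl-6-methylocta-1,7-diyn-1-yl}-8-hydroxycalamenene; 29 propargyl bromide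
Product: 30 (1S,4R)-7-{(3R,6S)-8-[benzyl(dimethyl)silyl]-3-isopropyl-6-methylocta-1,7-diyn-1-yl}-8-(prop-2-yn-1-yloxy)calamenene
Conditions: 29, K2CO3, dry DMF, rt
Reagents that add atoms: none
Why: Williamson etherification with a very reactive propargylic bromide in an aprotic medium should outrun both base-induced benzofuran closure and desilylation, which needs a protic nucleophile.

Step 20
Reactants: 30 (1S,4R)-7-{(3R,6S)-8-[benzyl(dimethyl)silyl]-3-isopropyl-6-methylocta-1,7-diyn-1-yl}-8-(prop-2-yn-1-yloxy)calamenene
Product: 31 (1S,4R,1'S,4'R) O–CH2-bridged biaryl (6H-benzo[c]chromene core: C7–C5' bond spanned by C8–O–CH2–C6') carrying SiMe2Bn at C8'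
Conditions: RhCl(PPh3)3 (10 mol %), degassed toluene, 110 °C, 30 added by syringe pump to a final 0.003 M
Reagents that add atoms: none
Why: After loss of a phosphine, monovalent rhodium takes up two neighbouring alkynes and couples them oxidatively to a five-membered metallacycle of trivalent rhodium, the remaining tethered alkyne inserts, and reductive elimination releases aromatic ring B and returns the catalyst. The closest known reaction type is the rhodium- or cobalt-catalysed [2+2+2] cyclotrimerisation of fully tethered triynes, established for 2-alkynylaryl propargyl ethers (to 6H-benzo[c]chromenes), for octa-1,7-diynes (to tetralins) and for silyl-capped alkynes. Ring B closes by cycloaromatisation through the three new bonds C5'–C6', C7'–C8' and C4a'–C8a'; the saturated ring closes six-membered when C4a'–C8a' forms across the C4'–C3'–C2'–C1' chain, and the pyran closes six-membered when C5'–C6' forms across C7–C8–O–CH2. No sp3 stereocentre is created and the four existing ones (two of them propargylic C–H, untouched under neutral conditions) are carried through; the only new stereoelement is the twist of the bridged biaryl, which the C4' isopropyl group should bias and which the target does not define. Regiochemistry needs no control because each alkyne carbon can reach only the partner its tether allows; the step does need ring closure to win over oligomerisation at the one terminal alkyne, and the short tethers, the branching at C1' and C4', the silyl cap on the other terminus and slow addition at high dilution serve this. Unit A is already bonded to C5' as the substituent of a linear alkyne, so the crowded C7–C5' bond itself never has to be made.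

Step 21
Reactants: 31 (1S,4R,1'S,4'R) O–CH2-bridged biaryl carrying SiMe2Bn at C8'
Product: 33 (1S,4R,1'S,4'R) O–CH2-bridged biaryl carrying OH at C8', via aryldimethylsilanol 32 (not isolated)
Conditions: TBAF, THF, 0 °C to rt; then 30% H2O2, KHCO3, MeOH, rt to 40 °C
Reagents that add atoms: hydrogen peroxide, OO
Why: In the Tamao–Fleming oxidation fluoride expels benzyl, the best carbanion leaving group on silicon, to give the silanol, whose peroxide adduct undergoes 1,2-migration of the aryl group from silicon to oxygen, so the oxygen lands exactly at C8'.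

Step 22
Reactants: 33 (1S,4R,1'S,4'R) O–CH2-bridged biaryl carrying OH at C8'
Product: 34 target, (1S,4R,1'S,4'R)-7,5'-bi(8-hydroxycalamenene)
Conditions: H2 (4 bar), Pd/C, EtOH–AcOH, 40 °C
Reagents that add atoms: none
Why: In this catalytic hydrogenolysis of a benzyl aryl ether the bridging CH2–O bond is the only benzylic C–O bond, its cleavage relieves the twist strain of the bridged biaryl, and it leaves exactly the C8 hydroxyl and the C6' methyl group.

## Compound list

1 | (+)-menthol, (1S,2R,5S)-2-isopropyl-5-methylcyclohexan-1-ol | C[C@H]1CC[C@H](C(C)C)[C@@H](O)C1 | starting material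
2 | (+)-menthone, (2R,5S)-2-isopropyl-5-methylcyclohexan-1-one | C[C@H]1CC[C@H](C(C)C)C(=O)C1 | intermediate
3 | (+)-menthone (E)-2,4,6-triisopropylbenzenesulfonylhydrazone | C[C@H]1CC[C@H](C(C)C)/C(=N/NS(=O)(=O)c2c(C(C)C)cc(C(C)C)cc2C(C)C)C1 | intermediate
4 | [(3S,6R)-6-isopropyl-3-methylcyclohex-1-en-1-yl]lithium | [Li]C1=C[C@@H](C)CC[C@@H]1C(C)C | intermediate
5 | (3S,6R)-6-isopropyl-3-methylcyclohex-1-ene-1-carbaldehyde | O=CC1=C[C@@H](C)CC[C@@H]1C(C)C | intermediate
6 | dimethyl succinate | COC(=O)CCC(=O)OC | starting material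
7 | (E)-4-[(3S,6R)-6-isopropyl-3-methylcyclohex-1-en-1-yl]-3-(methoxycarbonyl)but-3-enoic acid | COC(=O)/C(CC(=O)O)=C/C1=C[C@@H](C)CC[C@@H]1C(C)C | intermediate
8 | methyl (5S,8R)-4-hydroxy-8-isopropyl-5-methyl-5,6,7,8-tetrahydronaphthalene-2-carboxylate | COC(=O)c1cc2c(c(O)c1)[C@@H](C)CC[C@@H]2C(C)C | intermediate
9 | methyl (5S,8R)-4-acetoxy-8-isopropyl-5-methyl-5,6,7,8-tetrahydronaphthalene-2-carboxylate | COC(=O)c1cc2c(c(OC(C)=O)c1)[C@@H](C)CC[C@@H]2C(C)C | intermediate
10 | (5R,8S)-3-(hydroxymethyl)-5-isopropyl-8-methyl-5,6,7,8-tetrahydronaphthalen-1-ol | OCc1cc2c(c(O)c1)[C@@H](C)CC[C@@H]2C(C)C | intermediate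
11 | (1S,4R)-8-hydroxycalamenene, (5R,8S)-5-isopropyl-3,8-dimethyl-5,6,7,8-tetrahydronaphthalen-1-ol | Cc1cc2c(c(O)c1)[C@@H](C)CC[C@@H]2C(C)C | intermediate
12 | (1S,4R)-8-(methoxymethoxy)calamenene | Cc1cc2c(c(OCOC)c1)[C@@H](C)CC[C@@H]2C(C)C | intermediate
13 | (1S,4R)-7-lithio-8-(methoxymethoxy)calamenene | Cc1cc2c(c(OCOC)c1[Li])[C@@H](C)CC[C@@H]2C(C)C | intermediate
14 | (1S,4R)-7-iodo-8-(methoxymethoxy)calamenene | Cc1cc2c(c(OCOC)c1I)[C@@H](C)CC[C@@H]2C(C)C | intermediate
15 | lithium (3S,6R)-6-isopropyl-3-methylcyclohex-1-en-1-olate | [Li]OC1=C[C@@H](C)CC[C@@H]1C(C)C | intermediate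
16 | {[(3S,6R)-6-isopropyl-3-methylcyclohex-1-en-1-yl]oxy}trimethylsilane | C[Si](C)(C)OC1=C[C@@H](C)CC[C@@H]1C(C)C | intermediate
17 | trimethylsilyl (2R,5S)-2-isopropyl-5-methyl-6-oxohexanoate | O=C[C@@H](C)CC[C@H](C(C)C)C(=O)O[Si](C)(C)C | intermediate
18 | (2R,5S)-2-isopropyl-5-methyl-6-oxohexanoic acid | O=C[C@@H](C)CC[C@H](C(C)C)C(=O)O | intermediate
19 | (2R,5S)-2-isopropyl-5-methylhept-6-ynoic acid | C#C[C@@H](C)CC[C@H](C(C)C)C(=O)O | intermediate
20 | (2R,5S)-2-isopropyl-5-methylhept-6-yn-1-ol | C#C[C@@H](C)CC[C@H](C(C)C)CO | intermediate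
21 | benzyl(chloro)dimethylsilane | C[Si](C)(Cl)Cc1ccccc1 | starting material
22 | dilithium salt of 20 (lithium alkoxide and lithium acetylide) | [Li]C#C[C@@H](C)CC[C@H](C(C)C)CO[Li] | intermediate
23 | O,C-bis[benzyl(dimethyl)silyl] derivative of 20 | C[Si](C)(Cc1ccccc1)C#C[C@@H](C)CC[C@H](C(C)C)CO[Si](C)(C)Cc1ccccc1 | intermediate
24 | (2R,5S)-7-[benzyl(dimethyl)silyl]-2-isopropyl-5-methylhept-6-yn-1-ol | C[Si](C)(Cc1ccccc1)C#C[C@@H](C)CC[C@H](C(C)C)CO | intermediate
25 | (2R,5S)-7-[benzyl(dimethyl)silyl]-2-isopropyl-5-methylhept-6-ynal | C[Si](C)(Cc1ccccc1)C#C[C@@H](C)CC[C@H](C(C)C)C=O | intermediate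
26 | benzyl[(3S,6R)-6-isopropyl-3-methylocta-1,7-diyn-1-yl]dimethylsilane | C[Si](C)(Cc1ccccc1)C#C[C@@H](C)CC[C@H](C(C)C)C#C | intermediate
27 | (1S,4R)-7-{(3R,6S)-8-[benzyl(dimethyl)silyl]-3-isopropyl-6-methylocta-1,7-diyn-1-yl}-8-(methoxymethoxy)calamenene | Cc1cc2c(c(OCOC)c1C#C[C@@H](C(C)C)CC[C@H](C)C#C[Si](C)(C)Cc1ccccc1)[C@@H](C)CC[C@@H]2C(C)C | intermediate
28 | (1S,4R)-7-{(3R,6S)-8-[benzyl(dimethyl)silyl]-3-isopropyl-6-methylocta-1,7-diyn-1-yl}-8-hydroxycalamenene | Cc1cc2c(c(O)c1C#C[C@@H](C(C)C)CC[C@H](C)C#C[Si](C)(C)Cc1ccccc1)[C@@H](C)CC[C@@H]2C(C)C | intermediate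
29 | propargyl bromide | C#CCBr | starting material
30 | (1S,4R)-7-{(3R,6S)-8-[benzyl(dimethyl)silyl]-3-isopropyl-6-methylocta-1,7-diyn-1-yl}-8-(prop-2-yn-1-yloxy)calamenene (triyne, key-step precursor) | Cc1cc2c(c(OCC#C)c1C#C[C@@H](C(C)C)CC[C@H](C)C#C[Si](C)(C)Cc1ccccc1)[C@@H](C)CC[C@@H]2C(C)C | intermediate
31 | (1S,4R,1'S,4'R) O–CH2-bridged biaryl, 6H-benzo[c]chromene core, C8'–SiMe2Bn (key-step product) | Cc1cc2c(c3c1-c1c(cc([Si](C)(C)Cc4ccccc4)c5c1[C@@H](C(C)C)CC[C@@H]5C)CO3)[C@@H](C)CC[C@@H]2C(C)C | intermediate
32 | (1S,4R,1'S,4'R) O–CH2-bridged biaryl, C8'–SiMe2OH | Cc1cc2c(c3c1-c1c(cc([Si](C)(C)O)c4c1[C@@H](C(C)C)CC[C@@H]4C)CO3)[C@@H](C)CC[C@@H]2C(C)C | intermediate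
33 | (1S,4R,1'S,4'R) O–CH2-bridged biaryl, C8'–OH | Cc1cc2c(c3c1-c1c(cc(O)c4c1[C@@H](C(C)C)CC[C@@H]4C)CO3)[C@@H](C)CC[C@@H]2C(C)C | intermediate
34 | CNP0145304.1, (1S,4R,1'S,4'R)-7,5'-bi(8-hydroxycalamenene) | Cc1cc2c(c(O)c1-c1c(C)cc(O)c3c1[C@@H](C(C)C)CC[C@@H]3C)[C@@H](C)CC[C@@H]2C(C)C | target

## Step count and risks

Total step count: 22 steps.
Longest linear sequence: 15 steps (steps 1–9, then 17–22). The diyne branch (steps 1 and 10–16) joins at step 17.

**Step 20 (key step).**
- What may go wrong: intermolecular alkyne coupling through the free C7'–H terminus (oligomerisation). The cascade may also stall, because the last C–C bond has to press the C6 methyl of unit A against the C4' isopropyl group in the bay of the bridged biaryl.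
- Fallback: ring B is no longer built on the biaryl bond, and two finished arenes are joined instead. The fallback sets out from phenol 11 and iodide 14.
- para-Bromination of 11 (Bu4NBr3, CH2Cl2–MeOH, 0 °C) should give (1S,4R)-5-bromo-8-hydroxycalamenene F1. MOMCl/iPr2NEt should convert this into its MOM ether F2.
- Bromine–lithium exchange (nBuLi, THF, −78 °C) followed by 2-isopropoxy-4,4,5,5-tetramethyl-1,3,2-dioxaborolane should give the C5 pinacol boronate F3.
- Suzuki–Miyaura coupling of F3 with 14 (Pd(OAc)2, SPhos, K3PO4, toluene–water, 100 °C) should give the bis-MOM biaryl F4. HCl in MeOH then removes both acetals, and the fallback comes back to the route at target 34.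

**Step 22.**
- What may go wrong: the buried benzylic ether may not reach the palladium surface, so cleavage is slow. Forcing conditions could start to saturate an arene.
- Fallback: the C–O bond is cleaved by a Lewis acid and the carbon is reduced in a separate radical step. The fallback sets out from 33.
- BBr3 (CH2Cl2, −78 to 0 °C) should open the benzyl aryl ether by bromide attack at CH2, giving the C6'-bromomethyl biaryl diol F5.
- F5 is reduced at once under neutral conditions (Bu3SnH, AIBN, toluene, 80 °C), so that the C8 phenol cannot close the ring again. The fallback comes back to the route at target 34.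

**Step 21.**
- What may go wrong: fluoride may expel the aryl group from silicon instead of benzyl (protodesilylation), helped by relief of the peri strain with the C1' methyl group.
- Fallback: silicon is activated by an electrophile instead of a nucleophile, and the order of the last two operations is reversed. The fallback sets out from 31.
- The bridge is hydrogenolysed first (conditions of step 22) to the ring-opened C8'-silyl biaryl phenol F6.
- ipso-Borodesilylation (BBr3, 2,6-di-tert-butylpyridine as HBr scavenger, CH2Cl2, 0 °C to rt, aqueous work-up) should give the C8' boronic acid F7.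
- H2O2/NaOH oxidises the C–B bond, and the fallback comes back to the route at target 34.

## Further compounds

F1 | step 20 | (1S,4R)-5-bromo-8-hydroxycalamenene | Brc1c(C)cc(O)c2c1[C@@H](C(C)C)CC[C@@H]2C
F2 | step 20 | (1S,4R)-5-bromo-8-(methoxymethoxy)calamenene | Brc1c(C)cc(OCOC)c2c1[C@@H](C(C)C)CC[C@@H]2C
F3 | step 20 | (1S,4R)-8-(methoxymethoxy)calamenene-5-boronic acid pinacol ester | CC1(C)OB(OC1(C)C)c1c(C)cc(OCOC)c2c1[C@@H](C(C)C)CC[C@@H]2C
F4 | step 20 | (1S,4R,1'S,4'R)-7,5'-bi[8-(methoxymethoxy)calamenene] | Cc1cc2c(c(OCOC)c1-c1c(C)cc(OCOC)c3c1[C@@H](C(C)C)CC[C@@H]3C)[C@@H](C)CC[C@@H]2C(C)C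
F5 | step 22 | C6'-bromomethyl analogue of the target (C8 and C8' free phenols) | Cc1cc2c(c(O)c1-c1c(CBr)cc(O)c3c1[C@@H](C(C)C)CC[C@@H]3C)[C@@H](C)CC[C@@H]2C(C)C
F6 | step 21 | ring-opened biaryl with C8–OH, C6'–CH3 and C8'–SiMe2Bn | Cc1cc2c(c(O)c1-c1c(C)cc([Si](C)(C)Cc4ccccc4)c3c1[C@@H](C(C)C)CC[C@@H]3C)[C@@H](C)CC[C@@H]2C(C)C
F7 | step 21 | ring-opened biaryl with C8–OH, C6'–CH3 and C8'–B(OH)2 | Cc1cc2c(c(O)c1-c1c(C)cc(B(O)O)c3c1[C@@H](C(C)C)CC[C@@H]3C)[C@@H](C)CC[C@@H]2C(C)C
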